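The closed, stirred vessel of the maple run holds the same charge as the elm run, so the elm readings show you how your maple run should begin. What you have to judge is the stretch from the last elm reading to 210 min.

| flask | starting material | partner | free catalyst | time |
|---|---|---|---|---|
| elm | 0.200 M | 0.220 M | 0.00400 M |  |
| alder | 0.0800 M | 0.100 M | 0.00400 M |  |
| cedar | 0.200 M | 0.220 M | 0.00600 M |  |
| birch | 0.300 M | 0.220 M | 0.00400 M |  |
| maple | 0.200 M | 0.220 M | 0.00400 M | 210 min |

- elm run (time / min: [target] / M): 1.4: 0.0113; 2.7: 0.0191; 5.1: 0.0308; 9.7: 0.0524; 18: 0.0707; 35: 0.0808
- alder run (time / min: [target] / M): 1.4: 0.0015; 2.7: 0.0052; 5.1: 0.0083; 9.7: 0.0124; 18: 0.0222; 35: 0.0313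
- cedar run (time / min: [target] / M): 1.4: 0.0156; 2.7: 0.0280; 5.1: 0.0458; 9.7: 0.0675; 18: 0.0880; 35: 0.0961
- birch run (time / min: [target] / M): 1.4: 0.0145; 2.7: 0.0265; 5.1: 0.0459; 9.7: 0.0695; 18: 0.0919; 35: 0.1018

(scatter of a reading: 0.001 M)

* the power of [starting material] that the first rate follows, about the charge of the elm run; measure it at two percent of starting material made into target (one fixed amount of target, the same in the runs compared)
* the power of [free catalyst] that the first rate follows, about the charge of the elm run; measure it at two percent of starting material made into target
* target in the maple run at 210 min, as a share of the starting material charged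

- Overall: starting material + partner -> target, with free catalyst as catalyst.
- Constant volume, constant temperature.
- What is held in complexes is read along with the free species.
- An order is taken over about fifteen percent of the charge, up and down.

Turn the question round: what would the maple run need in order to finish? Starting material is the limiting reagent, at 0.200 M against 0.220 M of partner. Elm stands at 0.0808 M at 35 min, so the missing 0.119 M would have to come in 175 min, a steady 6.81 × 10⁻⁴ M min⁻¹. Elm's last interval ran at 5.94 × 10⁻⁴ M min⁻¹, a little below that, so finishing asks that the rate stop falling and even rise.

The elm readings show it falling. The interval before ran at 0.00220 M min⁻¹, and the midpoints of the two intervals lie 12.7 min apart. This gives the fall-off constant λ, the fraction of the rate lost per minute, 0.104 min⁻¹, a reading with the scatter of its readings.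

Follow one catalyst molecule: at each fork it either turns over or drops out. Cedar, with more catalyst on the same starting material and partner, stands at 0.0961 M at 35 min, higher than elm, so I read elm's stall as lost catalyst, not as a balance of reaction. If the fall continues at λ, the rate at 35 min comes to about 2.46 × 10⁻⁴ M min⁻¹, and dividing by λ gives an estimated 0.00237 M still to come. My share for maple is therefore 41.6%.

The forecast gives orders of 0.8 in starting material and 0.95 in free catalyst and a share of 42.5%, 0.90 percentage points above mine, on this ground: “This suggests catalyst death linked to partner.”

The flask gives 1.0 and 1.0 for the orders, and 42.0% for maple against my 41.6%.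

    free catalyst + starting material + partner → target + free catalyst (99.00 M⁻² min⁻¹)
    2 partner ⇌ idle reagent dimer, settled at all times (6.780 M⁻¹)
    free catalyst + target → spent catalyst + target (1.230 M⁻¹ min⁻¹)

Watch the rate between 18 min and 35 min: if it falls off with λ near 0.104 min⁻¹, expect about the 41.6% reckoned above. Free catalyst that meets target becomes spent catalyst, and the maple run with that loss taken away proves its weight, reaching 95.8% instead of 42.0% at 210 min. That loss accounts for 93% of what is missing.

The runs come from a simulation with constants of no real substance, and the scatter is random.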